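**Plan**

Numbering: C1 = ring C(OH)(CH2OBz), C2 = CH(OBz), C3=C4 the ring alkene, C5 = CH(OBz), C6 = CH(OH), C7 = exocyclic CH2.
The only ring alkene, C3=C4, lies between two CH(OBz) carbons (C2, C5). Opened there, the cyclohexene is a 1,7-diene with two CH(OBz)–CH=CH2 ends and the free C1/C6 diol already in place.
Cuts, in order: C3=C4 (ring-closing metathesis); C5–C6 (carbonyl (benzoyloxy)allylation at C6); C2–OBz and the C1–C2 epoxide, back to an achiral pentadienyl benzoate.
Forward: a Wittig reaction joins a C3 ketone and a C3 ylide; monobenzoylation, epoxidation and benzoate opening set up C1/C2; allylation adds C5 and its vinyl group; the carbocycle is closed last, with no protecting group.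
Stereochemistry: C1 and C2 from Sharpless epoxidation (L-(+)-tartrate) with inversion at C2 on opening; C5 and C6 from the catalyst-controlled anti allylation; the cis alkene from the ring size.

Key step: step 8

Assumption: the sense of induction of the iridium–SEGPHOS catalyst in step 7 is taken from the parent allylation of aliphatic aldehydes; (S)-SEGPHOS is written for Si-face addition to aldehyde 11 and would be replaced by (R)-SEGPHOS if the sense proves opposite.

**Route**

Step 1
Reactants: 1 2,2-dimethyl-1,3-dioxan-5-one; 2 allyltriphenylphosphonium bromide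
Product: 4 2,2-dimethyl-5-(prop-2-en-1-ylidene)-1,3-dioxane, via allylidenetriphenylphosphorane 3 (not isolated)
Conditions: 2, n-BuLi, THF, 0 °C; then 1, −78 °C → rt
Reagents that add atoms: none
Why: Wittig olefination, in which the semi-stabilised allyl ylide 3 attacks the unhindered ketone through its α-carbon and the oxaphosphetane collapses to the 1,3-diene; no geometrical isomers arise because the two ring CH2O arms are equivalent.

Step 2
Reactants: 4 2,2-dimethyl-5-(prop-2-en-1-ylidene)-1,3-dioxane
Product: 5 2-(prop-2-en-1-ylidene)propane-1,3-diol
Conditions: PPTS (cat.), MeOH, rt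
Reagents that add atoms: none
Why: Acid-catalysed transacetalisation to methanol should release the 1,3-diol under conditions too mild to ionise the dienylic C–O bonds.

Step 3
Reactants: 5 2-(prop-2-en-1-ylidene)propane-1,3-diol
Product: 6 [(2E)-2-(hydroxymethyl)penta-2,4-dien-1-yl] benzoate
Conditions: vinyl benzoate (3 equiv), immobilised Burkholderia cepacia lipase, t-BuOMe, 30 °C
Reagents that add atoms: vinyl benzoate, C=COC(=O)c1ccccc1
Why: Lipase-catalysed transesterification with an enol ester is irreversible and, in 2-alkylidenepropane-1,3-diols, takes place at the hydroxymethyl group trans to the alkene substituent (the arm cis to the vinyl group is shielded), so the E-monobenzoate should form; no stereocentre arises, but this site selection decides which arm becomes C6 and hence the sense at C1 in step 4.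

Step 4
Reactants: 6 [(2E)-2-(hydroxymethyl)penta-2,4-dien-1-yl] benzoate
Product: 7 [(2R,3R)-3-ethenyl-2-(hydroxymethyl)oxiran-2-yl]methyl benzoate
Conditions: Ti(OiPr)4 (20 mol%), L-(+)-diisopropyl tartrate (24 mol%), t-BuOOH (2 equiv), 4 Å molecular sieves, CH2Cl2, −20 °C
Reagents that add atoms: tert-butyl hydroperoxide, CC(C)(C)OO
Why: Sharpless asymmetric epoxidation of the primary allylic alcohol, in which titanium binds the free CH2OH and delivers oxygen only to the allylic C1=C2 bond, and L-(+)-tartrate selects the face that gives the (2R,3R)-epoxide, setting C1 and (before inversion) C2 under reagent control.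

Step 5
Reactants: 7 [(2R,3R)-3-ethenyl-2-(hydroxymethyl)oxiran-2-yl]methyl benzoate
Product: 8 (2R,3S)-2-hydroxy-2-(hydroxymethyl)pent-4-ene-1,3-diyl dibenzoate
Conditions: PhCO2H (1.2 equiv), Ti(OiPr)4 (1.5 equiv), CH2Cl2, rt; aq. tartaric acid work-up
Reagents that add atoms: benzoic acid, OC(=O)c1ccccc1
Why: Titanium-alkoxide-mediated opening of a 2,3-epoxy alcohol by a carboxylic acid (C3-selective Sharpless opening), in which benzoate attacks the distal, allylically activated epoxide carbon with inversion, giving the trans C1–OH/C2–OBz pair while C1 keeps its configuration.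

Step 6
Reactants: 9 acrolein
Product: 10 prop-2-ene-1,1-diyl dibenzoate
Conditions: Bz2O (1.1 equiv), H2SO4 (cat.), CH2Cl2, 0 °C → rt
Reagents that add atoms: benzoic anhydride, O=C(OC(=O)c1ccccc1)c1ccccc1
Why: Acid-catalysed acylal formation, the anhydride adding across the aldehyde C=O of acrolein as in the preparation of allylidene diacetate; no stereocentre is formed.

Step 7
Reactants: 8 (2R,3S)-2-hydroxy-2-(hydroxymethyl)pent-4-ene-1,3-diyl dibenzoate; 10 prop-2-ene-1,1-diyl dibenzoate
Product: 12 (3S,4S,5S,6S)-5-[(benzoyloxy)methyl]-4,5-dihydroxyocta-1,7-diene-3,6-diyl dibenzoate, via aldehyde 11 (not isolated)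
Conditions: [Ir(cod)Cl]2 (2.5 mol%), (S)-SEGPHOS (5 mol%), 4-cyano-3-nitrobenzoic acid (10 mol%), Cs2CO3 (20 mol%), THF, 90 °C
Reagents that add atoms: none
Why: Iridium-catalysed transfer-hydrogenative carbonyl (acyloxy)allylation from the alcohol oxidation level, in which the primary alcohol is dehydrogenated to aldehyde 11 (the tertiary hydroxyl cannot be oxidised), 10 is ionised to an (E)-γ-benzoyloxy-σ-allyliridium species, and addition through a chair transition state gives the anti C6–OH/C5–OBz pair, with the ligand selecting the Si face of 11 so that C6 and C5 are both S; branched allylic benzoates next to a carbinol are the normal products of this reaction type, so the one at C2 should survive.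

Step 8
Reactants: 12 (3S,4S,5S,6S)-5-[(benzoyloxy)methyl]-4,5-dihydroxyocta-1,7-diene-3,6-diyl dibenzoate
Product: 13 [(1S,2S,5S,6S)-2,5-bis(benzoyloxy)-1,6-dihydroxycyclohex-3-en-1-yl]methyl benzoate (CNP0128482.4)
Conditions: second-generation Grubbs catalyst (H2IMes)(PCy3)Cl2Ru=CHPh (5 mol%), CH2Cl2 (5 mM), 40 °C
Reagents that add atoms: none
Why: Ring-closing olefin metathesis: the ruthenium benzylidene exchanges with one terminal vinyl group, the new alkylidene adds to the second vinyl group through a ruthenacyclobutane, and cycloreversion releases the ring alkene and ethene. The closest known reaction type is the ring-closing metathesis of 1,7-dienes that carry oxygen at both allylic positions, as used for conduritol-type cyclohexenetetrol esters. The six-membered carbocycle is closed at C3=C4 by joining the two vinyl CH carbons (1,7-diene to cyclohexene, the only ring formed), and the new alkene can only be cis in a ring of this size. No stereocentre is created; C1, C2, C5 and C6 arrive fixed from steps 4, 5 and 7 and are not touched, since no acid or base is present. The step needs ring closure to win over oligomerisation and over chelation of ruthenium by the allylic benzoates; high dilution, loss of ethene, the fully substituted C1 (gem-disubstituent effect) and the erythro C1/C6 diol, which lets the two arms lie gauche, should secure this, and the catalyst tolerates free hydroxyl groups.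

**Compound list**

1 | 2,2-dimethyl-1,3-dioxan-5-one | CC1(C)OCC(=O)CO1 | starting material
2 | allyltriphenylphosphonium bromide | C=CC[P+](c1ccccc1)(c1ccccc1)c1ccccc1.[Br-] | starting material
3 | allylidenetriphenylphosphorane | C=CC=P(c1ccccc1)(c1ccccc1)c1ccccc1 | intermediate
4 | 2,2-dimethyl-5-(prop-2-en-1-ylidene)-1,3-dioxane | CC1(C)OCC(=CC=C)CO1 | intermediate
5 | 2-(prop-2-en-1-ylidene)propane-1,3-diol | OCC(CO)=CC=C | intermediate
6 | [(2E)-2-(hydroxymethyl)penta-2,4-dien-1-yl] benzoate | OC/C(COC(=O)c1ccccc1)=C\C=C | intermediate
7 | [(2R,3R)-3-ethenyl-2-(hydroxymethyl)oxiran-2-yl]methyl benzoate | OC[C@]1(COC(=O)c2ccccc2)O[C@@H]1C=C | intermediate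
8 | (2R,3S)-2-hydroxy-2-(hydroxymethyl)pent-4-ene-1,3-diyl dibenzoate | OC[C@@](O)(COC(=O)c1ccccc1)[C@@H](OC(=O)c1ccccc1)C=C | intermediate
9 | acrolein | C=CC=O | starting material
10 | prop-2-ene-1,1-diyl dibenzoate | C=CC(OC(=O)c1ccccc1)OC(=O)c1ccccc1 | intermediate
11 | (2R,3S)-2-formyl-2-hydroxypent-4-ene-1,3-diyl dibenzoate | O=C[C@@](O)(COC(=O)c1ccccc1)[C@@H](OC(=O)c1ccccc1)C=C | intermediate
12 | (3S,4S,5S,6S)-5-[(benzoyloxy)methyl]-4,5-dihydroxyocta-1,7-diene-3,6-diyl dibenzoate | O=C(c1ccccc1)OC[C@@]([C@@H](O)[C@@H](OC(=O)c1ccccc1)C=C)(O)[C@@H](OC(=O)c1ccccc1)C=C | intermediate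
13 | [(1S,2S,5S,6S)-2,5-bis(benzoyloxy)-1,6-dihydroxycyclohex-3-en-1-yl]methyl benzoate | O=C(OC[C@@]1(O)[C@@H](OC(=O)c2ccccc2)C=C[C@H](OC(=O)c2ccccc2)[C@@H]1O)c1ccccc1 | target

**Step count and risks**

Total step count: 8. Longest linear sequence: 7 steps (1, 2, 3, 4, 5, 7, 8); step 6 is a one-step side branch.

Steps most likely to fail:

Step 7. Under the hot, mildly basic conditions a benzoyl group may migrate between the CH2OBz and CH2OH arms (which would scramble C1) or from C2 to the primary hydroxyl. The hindered neopentyl-type alcohol may also be dehydrogenated slowly, aldehyde 11 may undergo α-ketol rearrangement, or catalyst control of the aldehyde face may be incomplete. Fallback, setting out from 8: oxidation with Dess–Martin periodinane (NaHCO3, CH2Cl2, 0 °C) should give aldehyde 11, this time isolated crude. 3-Bromoprop-1-en-1-yl benzoate F1 is made from acrolein 9 and benzoyl bromide (ZnCl2 cat., 1,4-addition). F1 and 11 are then combined with CrCl2 in THF (Nozaki–Hiyama-type γ-acyloxyallylation, neutral, 0 °C → rt). The allylchromium reagent should add through a chair transition state to give the anti hydroxy benzoate, with the aldehyde face chosen by Felkin–Anh substrate control. The sequence comes back to the route at 12.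

Step 3. Acylation may be poorly site-selective between the two primary allylic hydroxyl groups, or slow with a benzoyl donor, giving the Z-monobenzoate and dibenzoate as well. Fallback, setting out from 5: iodoetherification (I2, NaHCO3, MeCN, 0 °C) uses a temporary ring to tell the arms apart. Only the hydroxymethyl group cis to the vinyl group can reach the inner carbon of the terminal alkene (5-exo closure), which should give [5-(iodomethyl)-2,5-dihydrofuran-3-yl]methanol F2. The remaining hydroxyl is benzoylated (BzCl, pyridine, CH2Cl2, 0 °C) to [5-(iodomethyl)-2,5-dihydrofuran-3-yl]methyl benzoate F3. Zinc dust in EtOH/AcOH then opens the ring by reductive β-elimination, regenerating the diene and freeing the cis hydroxymethyl group. The sequence comes back to the route at 6.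

Step 4. Epoxidation directed by a hydroxymethyl group cis to the C3 substituent is slow and may give modest enantioface selectivity, and the titanium alkoxide may open the vinyl epoxide during the long reaction. Fallback, setting out from 6: Shi epoxidation with a fructose-derived ketone catalyst, Oxone and K2CO3 in buffered MeCN/dimethoxymethane at 0 °C. This is a metal-free dioxirane oxygen transfer to the more substituted alkene of the diene; the catalyst enantiomer is chosen by the spiro transition-state model to give the (2R,3R)-epoxide. It comes back to the route at 7.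

Further compounds
F1 | step 7 | 3-bromoprop-1-en-1-yl benzoate (E/Z mixture) | BrCC=COC(=O)c1ccccc1
F2 | step 3 | [5-(iodomethyl)-2,5-dihydrofuran-3-yl]methanol (racemic) | OCC1=CC(CI)OC1
F3 | step 3 | [5-(iodomethyl)-2,5-dihydrofuran-3-yl]methyl benzoate (racemic) | O=C(OCC1=CC(CI)OC1)c1ccccc1
F0 | step 4 | none | none
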